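**Assumption:** the target SMILES has no stereocentre and no stereogenic double bond (the only non-aromatic alkene is endocyclic), so the compound is achiral and no enantioselective operation is needed.

## Retrosynthetic overview

1. The 2,2-dimethylpyran ring is formed last, by oxidising a 5'-prenyl-3',4'-catechol isoflavone (o-quinone → o-quinone methide → oxa-6π closure).
2. The C3–C1' bond and the pyranone ring are made together: the prenylcatechol is oxidatively dearomatised to its o-quinone, an o-hydroxyaryl enaminone adds to it, and the chromone closes with loss of Me2NH.
3. The quinone precursor, 3-prenylcatechol, comes from catechol by ortho C-prenylation, which desymmetrises the feedstock.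
4. The enaminone comes from commercial 2',4'-dihydroxy-6'-methoxyacetophenone, which already carries the 5-OMe/7-OH pattern.
5. Ring order: the A and B rings are purchased, the pyranone C ring is formed in the quinone coupling, and the chromene ring is formed last.

## Route

**Step 1**
Reactants: 1, catechol (benzene-1,2-diol); 2, prenyl bromide (1-bromo-3-methylbut-2-ene)
Product: 3, 3-(3-methylbut-2-en-1-yl)benzene-1,2-diol (3-prenylcatechol)
Conditions: 1 (3 equiv), NaH (1.0 equiv), toluene, 0 °C → rt, Ar; then 2 (1.0 equiv), rt, 16 h; aq. NH4Cl; excess 1 washed out with water, chromatography
Reagents that add atoms: prenyl bromide (2), CC(C)=CCBr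
Why: Claisen-type ortho C-alkylation of a sodium phenoxide tight ion pair in a non-polar solvent puts the allylic electrophile on the carbon ortho to O–, which in catechol is C3; the yield is expected to be modest (roughly 30–40%), but catechol is cheap and used in excess.

**Step 2**
Reactants: 4, 1-(2,4-dihydroxy-6-methoxyphenyl)ethan-1-one; 5, tert-butoxybis(dimethylamino)methane (Bredereck's reagent)
Product: 6, (E)-1-(2,4-dihydroxy-6-methoxyphenyl)-3-(dimethylamino)prop-2-en-1-one
Conditions: 5 (3 equiv), THF, 60 °C, 3 h; pH 6–7 phosphate buffer work-up (no strong acid)
Reagents that add atoms: Bredereck's reagent (5), CC(C)(C)OC(N(C)C)N(C)C (supplies the =CH–NMe2 unit)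
Why: Aminomethylenation of the methyl ketone gives the push-pull (E)-enaminone; the aminal ester has no transferable methyl group, so the free 4-OH is not O-methylated as it could be with DMF-DMA.

**Step 3 (key step, part 1: oxidative dearomatisation)**
Reactants: 3, 3-prenylcatechol
Product: 7, 3-(3-methylbut-2-en-1-yl)cyclohexa-3,5-diene-1,2-dione (3-prenyl-o-benzoquinone), kept as a cold solution and not isolated
Conditions: 3 (1.25 equiv relative to 6), PhI(OAc)2 (1.20 equiv relative to 6), MeCN (0.05 M), –30 °C, 10 min, Ar; solution used at once in step 4
Reagents that add atoms: none (PhI(OAc)2 only removes two hydrogens; PhI and AcOH are by-products)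
Why: Two-electron hypervalent-iodine oxidation of a catechol to its o-quinone is fast and clean at low temperature; the oxidant is sub-stoichiometric to 3 so none is left to attack the enaminone, and the cold, dilute, weakly acidic medium slows tautomerisation of 7 to the quinone methide.

**Step 4 (key step, part 2: C–C coupling and chromone annulation, same flask as step 3)**
Reactants: 7, 3-prenyl-o-benzoquinone (solution from step 3); 6, the enaminone
Product: 8, 3-[3,4-dihydroxy-5-(3-methylbut-2-en-1-yl)phenyl]-7-hydroxy-5-methoxy-4H-chromen-4-one
Conditions: 6 (1.0 equiv) in MeCN/AcOH 4:1 added to the solution of 7 at –30 °C; –30 °C → rt, 2 h; then 60 °C, 1 h; Ar; aqueous work-up, chromatography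
Reagents that add atoms: none (AcOH is not incorporated; Me2NH is lost)
Why: Proposed new method: the enaminone α-carbon of 6 adds 1,4 to 7 at C5, the unhindered β-position remote from the prenyl group where C-nucleophiles attack 3-alkyl-o-quinones. Tautomerisation restores the catechol, and the ortho-phenol then closes onto the aminomethylene carbon with loss of Me2NH (held as its acetate so it cannot add to 7) to give the chromone. The closest known reaction types are the Nenitzescu-type conjugate addition of enaminones to quinones, the oxidative Michael coupling of catechols with 1,3-dicarbonyls (coumestan synthesis), and the α-functionalisation/chromone annulation of o-hydroxyaryl enaminones with electrophiles.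

Note on step 4: any 8 that is oxidised by surplus 7 can only proceed to the step 5 product, so a mixture of 8 and 9 can be taken forward together.

**Step 5**
Reactants: 8, the 5'-prenyl catechol isoflavone
Product: 9, glycyrrhizaisoflavone B, 7-hydroxy-3-(8-hydroxy-2,2-dimethyl-2H-chromen-6-yl)-5-methoxy-4H-chromen-4-one
Conditions: DDQ (1.1 equiv), anhydrous 1,4-dioxane, rt → 60 °C, 1–2 h; filter off DDQH2, chromatography
Reagents that add atoms: none
Why: DDQ oxidises the catechol to its o-quinone, which tautomerises at the prenyl CH2 to the vinyl o-quinone methide and closes by oxa-6π electrocyclisation (the pathway of the DDQ dehydrogenative cyclisation of o-prenylphenols and of the ubiquinone → ubichromenol isomerisation). Only the 4'-oxygen is ortho to the prenyl group, so one chromene regioisomer is possible and no stereocentre is created.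

## Compound list

1 | catechol | Oc1ccccc1O | starting material
2 | prenyl bromide | CC(C)=CCBr | starting material
3 | 3-(3-methylbut-2-en-1-yl)benzene-1,2-diol | CC(C)=CCc1cccc(O)c1O | intermediate
4 | 1-(2,4-dihydroxy-6-methoxyphenyl)ethan-1-one | COc1cc(O)cc(O)c1C(C)=O | starting material
5 | tert-butoxybis(dimethylamino)methane | CC(C)(C)OC(N(C)C)N(C)C | starting material
6 | (E)-1-(2,4-dihydroxy-6-methoxyphenyl)-3-(dimethylamino)prop-2-en-1-one | COc1cc(O)cc(O)c1C(=O)/C=C/N(C)C | intermediate
7 | 3-(3-methylbut-2-en-1-yl)cyclohexa-3,5-diene-1,2-dione (solution, not isolated) | CC(C)=CCC1=CC=CC(=O)C1=O | intermediate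
8 | 3-[3,4-dihydroxy-5-(3-methylbut-2-en-1-yl)phenyl]-7-hydroxy-5-methoxy-4H-chromen-4-one | COc1cc(O)cc2occ(-c3cc(O)c(O)c(CC=C(C)C)c3)c(=O)c12 | intermediate
9 | glycyrrhizaisoflavone B | COc1cc(O)cc2occ(-c3cc(O)c4c(c3)C=CC(C)(C)O4)c(=O)c12 | target

## Summary

Total step count: 5 (steps 3 and 4 are run in one flask, so there are four isolations).
Longest linear sequence: 4 steps (1 → 3 → 7 → 8 → 9, i.e. steps 1, 3, 4, 5); step 2 is the convergent branch.

Three steps most likely to fail:

1. **Step 4 (with the quinone from step 3).** The quinone 7 may tautomerise and electrocyclise to 2,2-dimethyl-2H-chromen-8-ol before C–C bond formation. It may also react at oxygen (hetero-Diels–Alder with the enaminone), add at C4, or be attacked by the electron-rich A ring of 6.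
   Fallback: abandon the quinone addition and use that chromenol in a cross-coupling. It is made deliberately from 3 with Ag2O/Et3N, or from catechol via the mono-(1,1-dimethylpropargyl) ether and aromatic Claisen rearrangement. O-silylate it, carry out Ir-catalysed C–H borylation at C6 (the only arene C–H without an ortho substituent), and Suzuki-couple with 3-iodo-7-hydroxy-5-methoxychromone (from 6 and I2), then desilylate.

2. **Step 1.** Direct C-prenylation may give mainly O-prenyl ether, the 4-prenyl isomer or dialkylation.
   Fallback: directed ortho-metalation. Convert catechol to its bis(MOM) ether, lithiate with n-BuLi/TMEDA, transmetalate to copper, add prenyl bromide, and remove the MOM groups under mild acid to give 3 as a single regioisomer.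

3. **Step 5.** DDQ may over-oxidise the polyphenol, or the intermediate o-quinone may be intercepted before it tautomerises.
   Fallback: non-quinone ring closure. Treat 8 with PhSeCl for 6-endo selenoetherification by the 4'-OH, giving the 3-phenylseleno-2,2-dimethylchroman, then H2O2 for selenoxide syn-elimination to the chromene 9.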